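## Retrosynthetic overview

1. The target is traced back to 6α-silyloxy-drim-7-ene-1β,11,12-triol: late acylation of O1 with (E)-4-methoxycinnamoyl chloride, Swern oxidation of the 11,12-diol to the dial, and C6 desilylation last.
2. Ring B and the quaternary C10 come from a Diels–Alder reaction of the ring-A diene C10=C5–C6=C7 (C1 pivalate, R) with dimethyl acetylenedicarboxylate anti to O1. Alpha-face hydroboration of C5=C6 then sets 5α-H and 6α-OH, and deconjugative kinetic protonation sets C9.
3. The diene comes from CBS reduction of 2,4,4-trimethyl-3-vinylcyclohex-2-enone, itself made by vinyl addition/transposition on 3-ethoxy-2,6,6-trimethylcyclohex-2-enone.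
4. Ring A is made from 3-ethoxy-2-methylcyclobut-2-enone (atoms C5, C10, C1, C2) plus isopropenyllithium (C4, C3) and MeI, by addition, 4π ring opening, 6π ring closure and C-methylation. Ring order: four-membered ring, then ring A, then ring B.
5. Enabling feature: in ring A the C2–C3 edge is two bare CH2 groups between the oxygenated C1 and C4, which carries two identical methyls. Ring A therefore divides into a cyclobutenone (C5 carbonyl, C10–Me, C1–OEt, C2) and a C4–C3 alkenyl unit; the electrocyclization termini C2 and C3 are unsubstituted and C4 is completed by methylation without creating a stereocentre.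

Key step: step 2

Remark: bicyclic compounds carry drimane numbering (C1 = oxygenated carbon of ring A, C4 = gem-dimethyl carbon, C5/C10 = ring fusion, C11 on C9, C12 on C8); beta is the face of the C10 methyl group.

## Route

Step 1
Reactants: 1 acetyl chloride; 2 1-ethoxyprop-1-yne
Product: 4 3-ethoxy-2-methylcyclobut-2-en-1-one, via ketene 3 (not isolated)
Conditions: Et3N, Et2O, 0 °C to rt
Reagents that add atoms: none
Why: Ketene formed in situ by dehydrochlorination should undergo the established regioselective [2+2] cycloaddition with the ynol ether, the nucleophilic methyl-bearing alkyne carbon bonding to the ketene carbonyl carbon, to give the 3-alkoxycyclobutenone.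

Step 2
Reactants: 4 3-ethoxy-2-methylcyclobut-2-en-1-one; 5 2-bromopropene
Product: 10 3-ethoxy-2,6,6-trimethylcyclohex-2-en-1-one, via isopropenyllithium 6 (not isolated), via lithium cyclobutenolate 7 (not isolated), via lithium trienolate 8 (not isolated), via lithium cyclohexadienolate 9 (not isolated)
Conditions: 5, t-BuLi (2 equiv), THF, −78 °C; add 4, −78 °C to 25 °C; then MeI, DMPU, −78 °C to 0 °C
Reagents that add atoms: iodomethane, CI
Why: Isopropenyllithium 6 should add 1,2 to the carbonyl of 4; on warming, alkoxide 7 should undergo oxyanion-accelerated conrotatory 4π opening of the cyclobutene (cleaving the bond between the carbinol carbon and the ring CH2) to trienolate 8, which should close by thermal disrotatory 6π electrocyclization between its two unsubstituted CH2 termini (the C2–C3 bond) to enolate 9, and C-methylation at the enolate carbon (C4) gives 10. The closest known reaction type is the two-carbon ring expansion of cyclobutenones to cyclohexenones by alkenyllithium addition, alkoxide-accelerated electrocyclic opening and hexatriene electrocyclization, followed by the standard alpha-prime alkylation of a 3-alkoxycyclohexenone enolate. Ring A is the only ring closed, in the 6π disrotatory mode, so the four-membered ring (C5, C10, C1, C2) becomes the six-membered ring by insertion of C4 and C3. No stereocentre survives in 10, because the carbinol centre of 7 is erased on ring opening and C4 receives two identical methyl groups. The step needs torquoselectivity, secured because the oxido group rotates outward and so places the isopropenyl group inward, cis to the ethoxyvinyl unit as the closure requires; it also needs 1,2-addition, secured by the hard organolithium at low temperature, and C- rather than O-methylation, secured by the lithium enolate with iodomethane.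

Step 3
Reactants: 10 3-ethoxy-2,6,6-trimethylcyclohex-2-en-1-one; 11 vinylmagnesium bromide
Product: 13 2,4,4-trimethyl-3-vinylcyclohex-2-en-1-one, via bromomagnesium alkoxide 12 (not isolated)
Conditions: CH2=CHMgBr, THF, 0 °C to rt; then 1 M aq. HCl, 0 °C
Reagents that add atoms: water, O
Why: 1,2-Addition of the Grignard reagent to the vinylogous ester followed by acid hydrolysis with allylic transposition (Stork–Danheiser sequence) should place the vinyl group on the carbon next to the gem-dimethyl centre (C5) and the carbonyl on the former ethoxy-bearing carbon (C1).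

Step 4
Reactants: 13 2,4,4-trimethyl-3-vinylcyclohex-2-en-1-one
Product: 14 (R)-2,4,4-trimethyl-3-vinylcyclohex-2-en-1-ol
Conditions: (S)-2-methyl-CBS-oxazaborolidine [(S)-1-methyl-3,3-diphenyltetrahydro-1H,3H-pyrrolo[1,2-c][1,3,2]oxazaborole] (10 mol%), catecholborane, toluene, −78 °C; aq. NaOH work-up
Reagents that add atoms: none
Why: In this Corey–Bakshi–Shibata reduction the catalyst distinguishes the trisubstituted alkenyl side (large) from the CH2 side (small), so the (S)-catalyst is expected to give the (R)-allylic alcohol and set C1, while catecholborane at −78 °C should leave the diene untouched.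

Step 5
Reactants: 14 (R)-2,4,4-trimethyl-3-vinylcyclohex-2-en-1-ol
Product: 15 (R)-2,4,4-trimethyl-3-vinylcyclohex-2-en-1-yl pivalate
Conditions: PivCl, pyridine, DMAP (cat.), CH2Cl2, 0 °C to rt
Reagents that add atoms: pivaloyl chloride, CC(C)(C)C(Cl)=O
Why: Standard DMAP-catalysed acylation gives an ester with no alpha hydrogen that should survive borane and amide base and is removed without an extra step in the hydride reduction of step 10.

Step 6
Reactants: 15 (R)-2,4,4-trimethyl-3-vinylcyclohex-2-en-1-yl pivalate; 16 dimethyl acetylenedicarboxylate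
Product: 17 dimethyl 1β-(pivaloyloxy)drima-5,8-diene-11,12-dioate
Conditions: toluene, BHT (cat.), 110 °C, sealed tube
Reagents that add atoms: none
Why: The thermal Diels–Alder reaction of the semicyclic diene with the symmetrical alkyne builds ring B and the quaternary C10, and the dienophile should approach the C10 terminus anti to the adjacent pseudoaxial pivaloyloxy group, which places the C10 methyl cis to the C1 oxygen.

Step 7
Reactants: 17 dimethyl 1β-(pivaloyloxy)drima-5,8-diene-11,12-dioate
Product: 19 dimethyl 6α-hydroxy-1β-(pivaloyloxy)drim-8-ene-11,12-dioate, via C6 alkylborane 18 (not isolated)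
Conditions: BH3·THF, THF, 0 °C to rt; then 30% H2O2, aq. NaOH, 0 °C
Reagents that add atoms: hydrogen peroxide, OO
Why: Hydroboration–oxidation of the electron-rich trisubstituted C5=C6 alkene (the tetrasubstituted diester alkene is electron-poor) should occur syn from the alpha face, opposite to the axial methyl groups on C10 and C4, with boron on C6, setting 5α-H (trans ring fusion) and 6α-OH together.

Step 8
Reactants: 19 dimethyl 6α-hydroxy-1β-(pivaloyloxy)drim-8-ene-11,12-dioate
Product: 20 dimethyl 6α-(tert-butyldimethylsilyloxy)-1β-(pivaloyloxy)drim-8-ene-11,12-dioate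
Conditions: TBSOTf, 2,6-lutidine, CH2Cl2, −78 °C to 0 °C
Reagents that add atoms: tert-butyldimethylsilyl trifluoromethanesulfonate, CC(C)(C)[Si](C)(C)OS(=O)(=O)C(F)(F)F
Why: Silylation of the hindered secondary alcohol with the silyl triflate gives an ether chosen to survive every later step up to the last one.

Step 9
Reactants: 20 dimethyl 6α-(tert-butyldimethylsilyloxy)-1β-(pivaloyloxy)drim-8-ene-11,12-dioate
Product: 22 dimethyl 6α-(tert-butyldimethylsilyloxy)-1β-(pivaloyloxy)drim-7-ene-11,12-dioate (9α-H), via lithium dienolate 21 (not isolated)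
Conditions: LiN(i-Pr)2, THF, −78 °C; then AcOH, −78 °C
Reagents that add atoms: none
Why: In this deconjugative isomerisation the amide base should remove the gamma proton at C7 to give extended enolate 21, and kinetic protonation at the alpha carbon C9 from the alpha face (opposite to the axial C10 methyl) should give the 7-ene with the C9 ester beta.

Step 10
Reactants: 22 dimethyl 6α-(tert-butyldimethylsilyloxy)-1β-(pivaloyloxy)drim-7-ene-11,12-dioate
Product: 23 6α-(tert-butyldimethylsilyloxy)drim-7-ene-1β,11,12-triol
Conditions: LiAlH4, Et2O, 0 °C to rt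
Reagents that add atoms: none
Why: LiAlH4 should reduce both methyl esters (the conjugated one by 1,2-addition) to primary alcohols and cleave the pivalate in the same operation, leaving the silyl ether intact.

Step 11
Reactants: 23 6α-(tert-butyldimethylsilyloxy)drim-7-ene-1β,11,12-triol
Product: 24 6α-(tert-butyldimethylsilyloxy)-11,12-bis(triethylsilyloxy)drim-7-en-1β-ol
Conditions: Et3SiCl, imidazole, CH2Cl2, −20 °C to 0 °C
Reagents that add atoms: chlorotriethylsilane, CC[Si](Cl)(CC)CC
Why: Chemoselective silylation should take the two primary hydroxyl groups, because the neopentyl-type secondary C1 hydroxyl reacts far more slowly with the chlorosilane at low temperature.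

Step 12
Reactants: 24 6α-(tert-butyldimethylsilyloxy)-11,12-bis(triethylsilyloxy)drim-7-en-1β-ol; 25 (E)-4-methoxycinnamoyl chloride
Product: 26 6α-(tert-butyldimethylsilyloxy)-11,12-bis(triethylsilyloxy)drim-7-en-1β-yl (E)-4-methoxycinnamate
Conditions: Et3N, DMAP (cat.), CH2Cl2, 0 °C to 40 °C
Reagents that add atoms: none
Why: DMAP-catalysed acylation of the only free hydroxyl group with the acid chloride installs the cinnamate, whose (E) geometry is carried over unchanged from 25.

Step 13
Reactants: 26 6α-(tert-butyldimethylsilyloxy)-11,12-bis(triethylsilyloxy)drim-7-en-1β-yl (E)-4-methoxycinnamate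
Product: 27 6α-(tert-butyldimethylsilyloxy)-11,12-dihydroxydrim-7-en-1β-yl (E)-4-methoxycinnamate
Conditions: AcOH/THF/H2O (3:1:1), rt
Reagents that add atoms: none
Why: Mild acid hydrolysis should cleave the primary triethylsilyl ethers much faster than the hindered secondary tert-butyldimethylsilyl ether and should not touch the cinnamate.

Step 14
Reactants: 27 6α-(tert-butyldimethylsilyloxy)-11,12-dihydroxydrim-7-en-1β-yl (E)-4-methoxycinnamate
Product: 28 6α-(tert-butyldimethylsilyloxy)-11,12-dioxodrim-7-en-1β-yl (E)-4-methoxycinnamate (9α-H)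
Conditions: (COCl)2, DMSO, CH2Cl2, −78 °C; then Et3N, −78 °C to −20 °C
Reagents that add atoms: none
Why: Swern oxidation activates both primary alcohols at once, so the 1,4-diol should go to the dialdehyde without lactol or lactone formation, and the cold amine base should leave the C9 stereocentre intact.

Step 15
Reactants: 28 6α-(tert-butyldimethylsilyloxy)-11,12-dioxodrim-7-en-1β-yl (E)-4-methoxycinnamate
Product: 29 6α-hydroxy-11,12-dioxodrim-7-en-1β-yl (E)-4-methoxycinnamate (target, CNP0283080.1)
Conditions: HF·pyridine, pyridine, THF, 0 °C to rt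
Reagents that add atoms: none
Why: Buffered fluoride desilylation under weakly acidic conditions should free the C6 hydroxyl without base-induced epimerisation at C9 or cleavage of the cinnamate.

## Compound list

1 | acetyl chloride | CC(Cl)=O | starting material
2 | 1-ethoxyprop-1-yne | CC#COCC | starting material
3 | ketene (not isolated) | C=C=O | intermediate
4 | 3-ethoxy-2-methylcyclobut-2-en-1-one | CCOC1=C(C)C(=O)C1 | intermediate
5 | 2-bromopropene | CC(Br)=C | starting material
6 | isopropenyllithium (not isolated) | [Li]C(C)=C | intermediate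
7 | lithium 3-ethoxy-2-methyl-1-(prop-1-en-2-yl)cyclobut-2-en-1-olate (racemic; not isolated) | [Li+].[O-]C1(C(C)=C)CC(OCC)=C1C | intermediate
8 | lithium (3E)-5-ethoxy-2,4-dimethylhexa-1,3,5-trien-3-olate (not isolated) | [Li+].C=C(C)/C([O-])=C(C)\C(OCC)=C | intermediate
9 | lithium 5-ethoxy-2,6-dimethylcyclohexa-1,5-dien-1-olate (not isolated) | [Li+].[O-]C1=C(C)CCC(OCC)=C1C | intermediate
10 | 3-ethoxy-2,6,6-trimethylcyclohex-2-en-1-one | CCOC1=C(C)C(=O)C(C)(C)CC1 | intermediate
11 | vinylmagnesium bromide | C=C[Mg]Br | starting material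
12 | bromomagnesium 3-ethoxy-2,6,6-trimethyl-1-vinylcyclohex-2-en-1-olate (racemic; not isolated) | CCOC1=C(C)C(O[Mg]Br)(C=C)C(C)(C)CC1 | intermediate
13 | 2,4,4-trimethyl-3-vinylcyclohex-2-en-1-one | C=CC1=C(C)C(=O)CCC1(C)C | intermediate
14 | (R)-2,4,4-trimethyl-3-vinylcyclohex-2-en-1-ol | O[C@@H]1CCC(C)(C)C(C=C)=C1C | intermediate
15 | (R)-2,4,4-trimethyl-3-vinylcyclohex-2-en-1-yl pivalate | CC(C)(C)C(=O)O[C@@H]1CCC(C)(C)C(C=C)=C1C | intermediate
16 | dimethyl acetylenedicarboxylate | COC(=O)C#CC(=O)OC | starting material
17 | dimethyl 1β-(pivaloyloxy)drima-5,8-diene-11,12-dioate (C1 oxygen and C10 methyl cis) | CC(C)(C)C(=O)O[C@@H]1CCC(C)(C)C2=CCC(C(=O)OC)=C(C(=O)OC)[C@@]12C | intermediate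
18 | dimethyl 6α-boranyl-1β-(pivaloyloxy)drim-8-ene-11,12-dioate (5α-H; not isolated) | CC(C)(C)C(=O)O[C@@H]1CCC(C)(C)[C@@H]2[C@@H](B)CC(C(=O)OC)=C(C(=O)OC)[C@@]12C | intermediate
19 | dimethyl 6α-hydroxy-1β-(pivaloyloxy)drim-8-ene-11,12-dioate (5α-H, trans-fused) | CC(C)(C)C(=O)O[C@@H]1CCC(C)(C)[C@@H]2[C@@H](O)CC(C(=O)OC)=C(C(=O)OC)[C@@]12C | intermediate
20 | dimethyl 6α-(tert-butyldimethylsilyloxy)-1β-(pivaloyloxy)drim-8-ene-11,12-dioate | CC(C)(C)C(=O)O[C@@H]1CCC(C)(C)[C@@H]2[C@@H](O[Si](C)(C)C(C)(C)C)CC(C(=O)OC)=C(C(=O)OC)[C@@]12C | intermediate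
21 | lithium dienolate of 20 (C7=C8, C9=C11 ester enolate; not isolated) | [Li+].CC(C)(C)C(=O)O[C@@H]1CCC(C)(C)[C@@H]2[C@@H](O[Si](C)(C)C(C)(C)C)C=C(C(=O)OC)C(=C([O-])OC)[C@@]12C | intermediate
22 | dimethyl 6α-(tert-butyldimethylsilyloxy)-1β-(pivaloyloxy)drim-7-ene-11,12-dioate (9α-H, C9 ester beta) | CC(C)(C)C(=O)O[C@@H]1CCC(C)(C)[C@@H]2[C@@H](O[Si](C)(C)C(C)(C)C)C=C(C(=O)OC)[C@H](C(=O)OC)[C@@]12C | intermediate
23 | 6α-(tert-butyldimethylsilyloxy)drim-7-ene-1β,11,12-triol | O[C@@H]1CCC(C)(C)[C@@H]2[C@@H](O[Si](C)(C)C(C)(C)C)C=C(CO)[C@H](CO)[C@@]12C | intermediate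
24 | 6α-(tert-butyldimethylsilyloxy)-11,12-bis(triethylsilyloxy)drim-7-en-1β-ol | O[C@@H]1CCC(C)(C)[C@@H]2[C@@H](O[Si](C)(C)C(C)(C)C)C=C(CO[Si](CC)(CC)CC)[C@H](CO[Si](CC)(CC)CC)[C@@]12C | intermediate
25 | (E)-4-methoxycinnamoyl chloride | COc1ccc(/C=C/C(Cl)=O)cc1 | starting material
26 | 6α-(tert-butyldimethylsilyloxy)-11,12-bis(triethylsilyloxy)drim-7-en-1β-yl (E)-4-methoxycinnamate | COc1ccc(/C=C/C(=O)O[C@@H]2CCC(C)(C)[C@@H]3[C@@H](O[Si](C)(C)C(C)(C)C)C=C(CO[Si](CC)(CC)CC)[C@H](CO[Si](CC)(CC)CC)[C@@]23C)cc1 | intermediate
27 | 6α-(tert-butyldimethylsilyloxy)-11,12-dihydroxydrim-7-en-1β-yl (E)-4-methoxycinnamate | COc1ccc(/C=C/C(=O)O[C@@H]2CCC(C)(C)[C@@H]3[C@@H](O[Si](C)(C)C(C)(C)C)C=C(CO)[C@H](CO)[C@@]23C)cc1 | intermediate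
28 | 6α-(tert-butyldimethylsilyloxy)-11,12-dioxodrim-7-en-1β-yl (E)-4-methoxycinnamate | COc1ccc(/C=C/C(=O)O[C@@H]2CCC(C)(C)[C@@H]3[C@@H](O[Si](C)(C)C(C)(C)C)C=C(C=O)[C@H](C=O)[C@@]23C)cc1 | intermediate
29 | 6α-hydroxy-11,12-dioxodrim-7-en-1β-yl (E)-4-methoxycinnamate | COc1ccc(/C=C/C(=O)O[C@@H]2CCC(C)(C)[C@@H]3[C@@H](O)C=C(C=O)[C@H](C=O)[C@@]23C)cc1 | target

## Step count and risks

Total step count: 15. Longest linear sequence: 15 steps (from 1 and 2 to 29).

The three steps most likely to fail are steps 2, 6 and 9.

**Step 2.** After ring opening, trienolate 8 may be diverted before it closes, by proton transfer, oligomerisation of the electron-rich triene or premature alkylation; enolate 9 may also be O-methylated. The fallback sets out from 4 (with 6 made from 5 as in the route) and comes back at 9. The adduct of 6 and 4 is quenched at −78 °C with aqueous NaHCO3 to give 3-ethoxy-2-methyl-1-(prop-1-en-2-yl)cyclobut-2-en-1-ol F1. F1 is silylated (Me3SiCl, imidazole) to trimethyl{[3-ethoxy-2-methyl-1-(prop-1-en-2-yl)cyclobut-2-en-1-yl]oxy}silane F2. Heating F2 in toluene with a trace of Et3N should open the neutral cyclobutene thermally, the silyloxy group rotating outward, to {[(3E)-5-ethoxy-2,4-dimethylhexa-1,3,5-trien-3-yl]oxy}trimethylsilane F3. F3 should close by 6π electrocyclization to [(5-ethoxy-2,6-dimethylcyclohexa-1,5-dien-1-yl)oxy]trimethylsilane F4. MeLi in THF then cleaves the silyl enol ether of F4 to lithium enolate 9, which is methylated to 10 as before. This replaces the anionic one-flask cascade by neutral, isolable intermediates and purely thermal pericyclic steps.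

**Step 6.** The pivaloyloxy group may discriminate poorly between the two faces of the diene during bond formation at C10, or the hindered terminus may react slowly while the diene decomposes. The fallback sets out from 13 and comes back at 17; it removes the stereocentre from the diene and sets C1 afterwards.
- Ketalisation of 13 (1,2-bis(trimethylsilyloxy)ethane, Me3SiOTf cat., CH2Cl2, −78 °C) gives 6,8,8-trimethyl-7-vinyl-1,4-dioxaspiro[4.5]dec-6-ene F5.
- Cycloaddition of F5 with 16 gives racemic dimethyl 1,1-(ethylenedioxy)drima-5,8-diene-11,12-dioate F6.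
- Mild aqueous acid gives racemic dimethyl 1-oxodrima-5,8-diene-11,12-dioate F7.
- Reagent-controlled CBS reduction of racemic F7 with the (S)-catalyst should turn the two enantiomers into separable diastereomeric (1R)-alcohols. The matched enantiomer (hydride from the alpha face, anti to the C10 methyl) gives dimethyl 1β-hydroxydrima-5,8-diene-11,12-dioate F8; the other gives dimethyl 1α-hydroxy-ent-drima-5,8-diene-11,12-dioate F9, which is removed by chromatography.
- Pivaloylation of F8 gives 17.

At most half of the material is used, and the ketal makes the C10 terminus no less hindered, so this answers poor facial selectivity rather than low reactivity.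

**Step 9.** Extended enolate 21 may expel the C6 silyloxide by vinylogous beta-elimination, or may be protonated at C7 or unselectively at C9. The fallback sets out from 19 and comes back at 22; it defers protection so that the C6 oxygen is an alkoxide that cannot leave. Treatment of 19 with two equivalents of LiN(i-Pr)2 should give the dilithium alkoxide–dienolate F10. Kinetic protonation with AcOH at −78 °C should give dimethyl 6α-hydroxy-1β-(pivaloyloxy)drim-7-ene-11,12-dioate F11, which is silylated with TBSOTf and 2,6-lutidine to 22.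

## Further compounds

F1 | step 2 | 3-ethoxy-2-methyl-1-(prop-1-en-2-yl)cyclobut-2-en-1-ol (racemic) | CCOC1=C(C)C(O)(C(C)=C)C1
F2 | step 2 | trimethyl{[3-ethoxy-2-methyl-1-(prop-1-en-2-yl)cyclobut-2-en-1-yl]oxy}silane (racemic) | CCOC1=C(C)C(O[Si](C)(C)C)(C(C)=C)C1
F3 | step 2 | {[(3E)-5-ethoxy-2,4-dimethylhexa-1,3,5-trien-3-yl]oxy}trimethylsilane | C=C(C)/C(O[Si](C)(C)C)=C(C)\C(OCC)=C
F4 | step 2 | [(5-ethoxy-2,6-dimethylcyclohexa-1,5-dien-1-yl)oxy]trimethylsilane | CCOC1=C(C)C(O[Si](C)(C)C)=C(C)CC1
F5 | step 6 | 6,8,8-trimethyl-7-vinyl-1,4-dioxaspiro[4.5]dec-6-ene | C=CC1=C(C)C2(CCC1(C)C)OCCO2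
F6 | step 6 | dimethyl 1,1-(ethylenedioxy)drima-5,8-diene-11,12-dioate (racemic) | COC(=O)C1=C(C(=O)OC)C2(C)C(=CC1)C(C)(C)CCC23OCCO3
F7 | step 6 | dimethyl 1-oxodrima-5,8-diene-11,12-dioate (racemic) | COC(=O)C1=C(C(=O)OC)C2(C)C(=CC1)C(C)(C)CCC2=O
F8 | step 6 | dimethyl 1β-hydroxydrima-5,8-diene-11,12-dioate | O[C@@H]1CCC(C)(C)C2=CCC(C(=O)OC)=C(C(=O)OC)[C@@]12C
F9 | step 6 | dimethyl 1α-hydroxy-ent-drima-5,8-diene-11,12-dioate | O[C@@H]1CCC(C)(C)C2=CCC(C(=O)OC)=C(C(=O)OC)[C@]12C
F10 | step 9 | dilithium alkoxide–dienolate of 19 (C6 alkoxide, C7=C8, C9=C11 ester enolate) | [Li+].[Li+].CC(C)(C)C(=O)O[C@@H]1CCC(C)(C)[C@@H]2[C@@H]([O-])C=C(C(=O)OC)C(=C([O-])OC)[C@@]12C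
F11 | step 9 | dimethyl 6α-hydroxy-1β-(pivaloyloxy)drim-7-ene-11,12-dioate (9α-H) | CC(C)(C)C(=O)O[C@@H]1CCC(C)(C)[C@@H]2[C@@H](O)C=C(C(=O)OC)[C@H](C(=O)OC)[C@@]12C
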